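Atom labels used throughout: ring B is a–b–c–d–e (a = spiro carbon shared with ring A, b = CH carrying the isopropyl group, c and d = CH2, e = spiro carbon that is also C2 of the pinane). Ring A is a–p–q–r–s–t (p = saturated ketone C=O, q = CMe2, r = C–OMe, s = C–Me, t = enone C=O). x is a temporary carbon that is later expelled from the ring.

## Analysis of the target

Compound 26 is a dispiro triad: a cyclohexenedione (ring A), a cyclopentane (ring B) and a 6,6-dimethylbicyclo[3.1.1]heptane (pinane) are joined through two adjacent quaternary carbons, a and e. It has five stereocentres: the pinane bridgeheads (1S,5R) and the contiguous set e, a and b (each R). Carbon d sits on the face of pinane C2 anti to the gem-dimethyl bridge, so a is syn to it; on ring B the isopropyl group, the enone carbonyl t and the pinane C3 methylene share one face, while the ketone p and the pinane bridgehead C1 lie on the other. Atom a is stereogenic only because p and t differ two bonds further out (CMe2 against C(Me)=C(OMe)), so its configuration must be set by telling two otherwise equivalent acyl groups apart. The sensitive groups are the vinylogous methyl ester (acid-labile), the 1,3-dicarbonyl pair on the quaternary carbon a (retro-Claisen cleavage by hard nucleophiles) and the pinane cyclobutane (rearranges if a cation develops at pinane C2). The difficulty lies in the vicinal quaternary spiro centres on the congested side of the bicycle, in the b and a configurations, which have no neighbouring handle other than each other, and in the position of the methoxy group. The route rests on reading the a–e bond as the C=C of an alkylidene of nopinone whose a-terminus carries a symmetric malonyl unit (the future p and t). The open face of that alkene, anti to the gem-dimethyl bridge, is where d must enter, and a ring can be closed across a=e in the same event.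

## Retrosynthetic reasoning

26 is traced back to the isopropenyl compound 25 and then to the tertiary carbinol 24. The isopropyl group is deliberately carried as C(OH)Me2 because the carbinol oxygen is the only handle on b that can reach ring A, and it can be removed at the end under neutral conditions (dehydration, hydrogenation).

The O–CH3 bond of 24 is cut to give the hydroxy trione 23. The methoxy group is placed last because the enol it caps is the acidic product of the ring-forming condensation. The forward step must discriminate the oxygen on r from that on t.

Ring A of 23 is opened at the s–t bond. This bond is chosen because t is the carbonyl cis to the substituent on b: in the precursor 22 it can be held as a γ-lactone with the carbinol oxygen, while the other carbonyl (p) already carries the chain q–r–s. An intramolecular Claisen condensation of the ethyl ketone enolate onto the lactone then builds ring A and fixes the configuration of a relative to b with no further control element.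

The chain of 22 is cut at the q–CH3 bond (to the β-diketone 21) and at the p–q bond (to the acid chloride 20 of lactone acid 18, and pentan-3-one 19). Methylation is placed before ring closure because at that stage q is the only doubly activated carbon in the molecule and sits, by way of the lactone, unambiguously on the side of p.

18 comes from the lactone ester 17 by ester cleavage, and 17 from the triester 15 by cutting both C–CH3 bonds of the carbinol. The forward reaction is a double methyl addition to the one unhindered ester, after which the alkoxide can lactonise only with the ester on its own face. This turns a symmetric malonate into two different carbonyl groups.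

15 is the methanolysis product of the Meldrum's ester 13. The stage is also the one at which b, α to an ester and with a not yet stereogenic, can be equilibrated relative to e alone.

13 is reconnected (a–x bond in place of a–b) to the cyclic α-diazo ketone 11 and hence the ketone 9: a Wolff ring contraction in the forward sense. The extra carbon x is not wasted; it becomes the ester carbon and finally the isopropyl methine.

9 is derived from alcohol 8 and the cycloadduct 6 by oxidation level changes only. 6 is cut at d–e and a–x, which returns the alkylidene Meldrum's acid 4 and the diene 5. These two bonds are cut together because e is then made from a planar carbon whose two faces the pinane distinguishes strongly, and because the a–e bond never has to be formed between two quaternary centres: it is already the alkene of 4.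

4 comes from nopinone 2 and Meldrum's acid 3 by Knoevenagel condensation, and 2 from (+)-β-pinene 1 by ozonolysis.

## Alternatives that were turned down

Alternative 1: The a–b bond is cut and ring A is carried as a hexasubstituted phloroglucinol attached to pinane C2. In the forward sense zerovalent palladium (Pd(PPh3)4) ionises the allylic carbonate A1, and the phenol attacks the internal allyl terminus through its ipso carbon (Tsuji–Trost dearomatisation). This closes ring B and gives the spiro dienone A2.
- For: ring A arrives complete, and the methoxy position is fixed on an arene by ordinary protecting-group chemistry. On this point the plan is stronger than the chosen route, which has to rely on site-selective O-methylation in step 14. Ring B, a and b are also made in one catalytic step.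
- Against: A1 needs the bulky aryl group on the quaternary pinane C2 on the face syn to the gem-dimethyl bridge. Every obvious way to make that bond passes through a cation or a congested addition at pinane C2 and risks cyclobutane opening.
- Against: in the key step O-allylation and attack at the terminal CH2 compete with ipso attack. The configurations of a (which ortho carbon ends on which face) and b (which π-allyl face) are both defined relative to e across a freely rotating aryl–e bond, with no substrate element to fix them.
- Comparison: the chosen route is longer in ring A, but it sets e by the facial bias of a small planar precursor and a by a covalent tether, not by hoped-for catalyst control over two centres.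

Alternative 2: The d–e bond is cut and a temporary a–d bond is added. A Corey–Chaykovsky reaction of dimethylsulfoxonium methylide with the nopinylidene dione A3 adds CH2 to e from the open face, and the enolate closes the spiro cyclopropane A4.
- For: ring A is carried intact from the start and the e centre is reached in very few steps, with the same facial sense as in the chosen route. On step count to e this plan is as good or better.
- Against: the cyclopropane then has to be opened at d by a carbon nucleophile that brings c and b. Any activation that helps (Lewis acid) ionises the a–e bond instead and gives a pinane C2 cation prone to Wagner–Meerwein rearrangement.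
- Against: ring B must finally be closed by alkylating the hindered, unsymmetrical dione enolate at a secondary carbon carrying an isopropyl group. O-alkylation and elimination are likely there, and both a and b are formed without control.
- Comparison: the chosen cycloaddition delivers d, c, b and the a–ring bond in one step, and postpones the a configuration to a step with an explicit tether.

Alternative 3: No skeletal bond is cut; a temporary O–C bond is used to desymmetrise ring A. Acid protonates the isopropenyl group of the symmetric trione A5, and the enol oxygen of the one carbonyl on the same face captures the tertiary cation to give the cyclic enol ether A6. C-methylation then has a single site, after which the ether is opened and the enol methylated.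
- For: the cis-only five-membered tether is as reliable for the configuration of a as the lactone used here. Ring A can be built symmetrically without a hindered intermolecular acylation, which makes it stronger than the chosen route at steps 11 and 13.
- Against: the step presupposes A5, so the vicinal quaternary a–e bond and the b/e relationship are not addressed by it. The tertiary C–O bond must later be broken through the same cation that formed it, under conditions where the closed ether is favoured. The methoxy position still has to be settled after opening.
- Comparison: the chosen route gets its tether as a by-product of installing the two methyl groups of the isopropyl unit, consumes it in the ring A closure and removes its oxygen by a neutral dehydration. The cyclic enol ether idea is kept only as a fallback (see step 13).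

Key step: step 3

Assumption: at the triester stage the ester on b is taken to be more stable on the ring B face of the pinane C3 methylene than on the face of the bulkier pinane bridgehead C1; this is the configuration required in 26.

## Route

Step 1
Reactants: 1 (+)-β-pinene
Product: 2 (−)-nopinone
Conditions: O3, CH2Cl2/MeOH, −78 °C; then Me2S, −78 °C → rt
Reagents that add atoms: ozone, [O-][O+]=O
Why: Ozonolysis with reductive work-up cleaves only the exocyclic C=CH2 bond and leaves the pinane skeleton and both bridgehead stereocentres untouched; no new stereocentre is formed.

Step 2
Reactants: 2 (−)-nopinone; 3 Meldrum's acid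
Product: 4 nopinylidene Meldrum's acid
Conditions: TiCl4, pyridine, THF, 0 °C → rt
Reagents that add atoms: none
Why: Knoevenagel condensation under TiCl4/pyridine activation, in which the titanium enolate of 3 adds to the titanium-bound ketone and the aldolate is dehydrated irreversibly, is the standard way to condense Meldrum's acid with ketones that fail under amine catalysis. The product has neither a new stereocentre nor an alkene geometry, because the two ring carbonyls on a are equivalent.

Step 3
Reactants: 4 nopinylidene Meldrum's acid; 5 (E)-1-(trimethylsilyloxy)buta-1,3-diene
Product: 6 dispiro silyloxycyclohexene adduct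
Conditions: 5 (3 equiv), PhMe, 60 °C, sealed tube
Reagents that add atoms: none
Why: The electron-poor C=C of 4 (a = C5 of the Meldrum's ring, e = pinane C2) and the electron-rich diene 5 should combine in a normal-demand Diels–Alder reaction, the closest known reaction type being the cycloaddition of alkylidene Meldrum's acids with 1-oxygenated butadienes. The addition is expected to be concerted but strongly asynchronous: the unsubstituted diene terminus, which carries the largest HOMO coefficient, bonds first to e, the β-carbon with the largest LUMO coefficient, and the silyloxy-bearing terminus x then closes onto a (ortho regiochemistry). The six-membered ring a–x–CH=CH–d–e is closed by this suprafacial [4+2] addition. The configuration at e is controlled by the pinane: the gem-dimethyl bridge, whose inner methyl group lies over one face of the exocyclic alkene, forces the diene onto the face of the methylene bridge, so d ends anti and a syn to the gem-dimethyl bridge, as in 26. The configuration at x depends on which way the diene is turned under the dienophile and is not controlled; this is harmless because x becomes a carbonyl carbon in step 5. Since both substituents on a are the same ring carbonyls, alkene geometry and endo/exo preference do not arise. The step therefore needs facial and regiochemical selectivity, secured by the bicycle and by the polarisation of both partners, and enough reactivity at a tetrasubstituted alkene, for which the rigid bis-lactone activation of the Meldrum's unit is relied on.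

Step 4
Reactants: 6 dispiro silyloxycyclohexene adduct
Product: 8 hydroxy spirocyclohexane Meldrum's ester, via saturated silyl ether 7 (not isolated)
Conditions: H2 (1 atm), Pt/C (5 wt%), EtOAc, rt; filter; then 1 M HCl, THF, 0 °C
Reagents that add atoms: none
Why: Heterogeneous hydrogenation saturates the cis-disubstituted ring alkene (Pt/C is chosen to limit allylic C–O hydrogenolysis). Brief aqueous acid then cleaves the trimethylsilyl ether without passing through the alkoxide, which would open the ring by retro-aldol loss of the Meldrum's acid anion.

Step 5
Reactants: 8 hydroxy spirocyclohexane Meldrum's ester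
Product: 9 spirocyclohexanone Meldrum's ester
Conditions: Dess–Martin periodinane, NaHCO3, CH2Cl2, 0 °C → rt
Reagents that add atoms: none
Why: Dess–Martin oxidation under bicarbonate buffering converts the hindered secondary alcohol into the ketone without base-induced retro-aldol cleavage, and it removes the uncontrolled stereocentre at x.

Step 6
Reactants: 9 spirocyclohexanone Meldrum's ester
Product: 11 α-diazo ketone, via trifluoroacetyl ketone 10 (not isolated)
Conditions: LiN(SiMe3)2, THF, −78 °C; CF3CO2CH2CF3; then MsN3, Et3N, H2O (1 equiv), MeCN, rt
Reagents that add atoms: 2,2,2-trifluoroethyl trifluoroacetate, O=C(OCC(F)(F)F)C(F)(F)F (its trifluoroacetyl group is carried only by 10); methanesulfonyl azide, CS(=O)(=O)N=[N+]=[N-]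
Why: Detrifluoroacetylative Regitz diazo transfer: the ketone can enolise only towards b because a is quaternary, the lithium enolate is C-trifluoroacetylated, and the resulting 1,3-diketone takes a diazo group from MsN3 with loss of the trifluoroacetyl group as its sulfonamide. The non-nucleophilic base and the mild second stage spare the Meldrum's ring and the easily cleaved a–x bond.

Step 7
Reactants: 11 α-diazo ketone
Product: 13 ring-contracted methyl ester, via ketene 12 (not isolated)
Conditions: hν (medium-pressure Hg lamp, Pyrex), MeOH, 0 °C → rt
Reagents that add atoms: methanol, CO
Why: Photochemical Wolff rearrangement of a cyclic, s-cis-locked α-diazo ketone leads to ring contraction: a migrates from x to b as nitrogen leaves, and x becomes the ketene carbon, which methanol traps as the methyl ester. The configuration at b arises from protonation of the ester enol and is not controlled here; it is set in step 8.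

Step 8
Reactants: 13 ring-contracted methyl ester
Product: 15 triester, via malonic half ester 14 (not isolated)
Conditions: NaOMe (3 equiv), MeOH, 65 °C; then 1 M HCl to pH 3, extraction; Me3SiCHN2, PhMe/MeOH, 0 °C
Reagents that add atoms: sodium methoxide, [Na+].[O-]C; trimethylsilyldiazomethane, C[Si](C)(C)C=[N+]=[N-]
Why: Methoxide opens the Meldrum's ring by acyl substitution and, at 65 °C, equilibrates b through its ester enolate, which is expected to place the ester on the ring B face of the smaller pinane C3 methylene. Esterification of the remaining acid then gives the triester, in which a is again not a stereocentre.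

Step 9
Reactants: 15 triester
Product: 17 lactone ester, via hydroxy diester 16 (not isolated)
Conditions: MeMgBr (3 equiv), CeCl3, THF, −78 → 0 °C; sat. aq. NH4Cl; then TsOH (cat.), CH2Cl2, rt
Reagents that add atoms: methylmagnesium bromide, C[Mg]Br
Why: Double Grignard addition (CeCl3 suppresses enolisation) should occur only at the ester on the tertiary carbon b, because the two esters on the quaternary carbon a are neopentyl and shielded by e. The tertiary alkoxide can reach only the ester on its own face and closes the γ-lactone by 5-exo-trig transesterification. This cis-only lactonisation distinguishes the two carbonyl groups on a and thereby fixes the configuration of a relative to b.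

Step 10
Reactants: 17 lactone ester
Product: 18 lactone acid
Conditions: LiI (6 equiv), pyridine, 100 °C; then 1 M HCl
Reagents that add atoms: none
Why: SN2 demethylation by iodide attacks the methyl group and not the shielded acyl carbon, so the hindered ester is cleaved while the tertiary-alkyl lactone, which offers no SN2 site, stays intact; no stereocentre is affected.

Step 11
Reactants: 18 lactone acid; 19 pentan-3-one
Product: 21 lactone β-diketone, via acid chloride 20 (not isolated)
Conditions: (COCl)2, DMF (cat.), CH2Cl2, 0 °C → rt; evaporate; then 19 (3 equiv), MgBr2·OEt2, i-Pr2NEt, CH2Cl2, rt
Reagents that add atoms: oxalyl chloride, O=C(Cl)C(Cl)=O (its chlorine is carried only by 20)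
Why: Vilsmeier-type activation gives an acid chloride that has no α-hydrogen and cannot form a ketene. C-acylation of 19 under soft enolisation (magnesium enolate from MgBr2·OEt2 and amine) gives the 1,3-diketone as its magnesium chelate, which protects it from a second acylation. The new methine stereocentre disappears in step 12.

Step 12
Reactants: 21 lactone β-diketone
Product: 22 gem-dimethyl lactone β-diketone
Conditions: MeI, K2CO3, acetone, 56 °C
Reagents that add atoms: iodomethane, CI
Why: C-alkylation of the enolate of a 2-substituted acyclic 1,3-diketone with MeI installs the second methyl group on q, the only doubly activated carbon. Because the other carbonyl on a is tied up in the lactone, the gem-dimethyl group can end only next to p, the carbonyl trans to the carbinol carbon.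

Step 13
Reactants: 22 gem-dimethyl lactone β-diketone
Product: 23 hydroxy trione (enol form)
Conditions: LiN(SiMe3)2 (2.2 equiv), THF, −78 → 0 °C; cold sat. aq. NH4Cl
Reagents that add atoms: none
Why: Intramolecular Claisen (Dieckmann-type) condensation: the only enolisable position is the CH2 of the ethyl ketone, and its lithium enolate attacks the lactone carbonyl in a 6-(enolendo)-exo-trig closure that expels the tertiary alkoxide; deprotonation of the new doubly activated C–H drives the equilibrium. Since the lactone carbonyl was the one cis to the substituent on b, ring A forms with t on the face of that substituent, which is the configuration of a in 26.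

Step 14
Reactants: 23 hydroxy trione (enol form)
Product: 24 methyl enol ether carbinol
Conditions: Me3SiCHN2, PhMe/MeOH, 0 °C
Reagents that add atoms: trimethylsilyldiazomethane, C[Si](C)(C)C=[N+]=[N-]
Why: O-methylation of the acidic enol with the diazoalkane leaves the tertiary alcohol untouched. Methylation is expected on the oxygen at r, flanked only by the CMe2 group, because the oxygen at t is buried beside the spiro centre and the cis carbinol, which can also hydrogen-bond to it.

Step 15
Reactants: 24 methyl enol ether carbinol
Product: 25 isopropenyl compound
Conditions: Burgess reagent, PhMe, 70 °C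
Reagents that add atoms: none
Why: Burgess dehydration proceeds by syn elimination of the intermediate sulfamate under neutral conditions, so no carbocation forms next to ring A. Six methyl hydrogens against one hindered ring hydrogen should favour the isopropenyl isomer, and b is not touched.

Step 16
Reactants: 25 isopropenyl compound
Product: 26 target compound
Conditions: H2 (1 atm), Pt/C (5 wt%), EtOAc, rt
Reagents that add atoms: none
Why: Catalytic hydrogenation reduces the 1,1-disubstituted alkene, while the tetrasubstituted conjugated enol ether alkene and the hindered ketones are inert. Pt/C is preferred to limit alkene migration towards b, so the configuration at b is retained.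

## Compound list

1 | (+)-β-pinene, (1R,5R)-6,6-dimethyl-2-methylidenebicyclo[3.1.1]heptane | C=C1CC[C@@H]2C[C@H]1C2(C)C | starting material
2 | (−)-nopinone, (1S,5R)-6,6-dimethylbicyclo[3.1.1]heptan-2-one | O=C1CC[C@@H]2C[C@H]1C2(C)C | intermediate
3 | Meldrum's acid, 2,2-dimethyl-1,3-dioxane-4,6-dione | CC1(C)OC(=O)CC(=O)O1 | starting material
4 | nopinylidene Meldrum's acid (alkene a=e between C5 of the dioxanedione and pinane C2; bridgeheads as in 2) | CC1(C)OC(=O)C(=C2CC[C@@H]3C[C@H]2C3(C)C)C(=O)O1 | intermediate
5 | (E)-1-(trimethylsilyloxy)buta-1,3-diene | C=C/C=C/O[Si](C)(C)C | starting material
6 | dispiro silyloxycyclohexene adduct (ring a–x(OSiMe3)–CH=CH–d–e; d anti to the gem-dimethyl bridge; both epimers at x) | CC1(C)OC(=O)C2(C(=O)O1)C(O[Si](C)(C)C)C=CC[C@@]21CC[C@@H]2C[C@H]1C2(C)C | intermediate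
7 | saturated silyl ether (6 with the ring alkene hydrogenated) | CC1(C)OC(=O)C2(C(=O)O1)C(O[Si](C)(C)C)CCC[C@@]21CC[C@@H]2C[C@H]1C2(C)C | intermediate
8 | hydroxy spirocyclohexane Meldrum's ester (OH on x; both epimers) | CC1(C)OC(=O)C2(C(=O)O1)C(O)CCC[C@@]21CC[C@@H]2C[C@H]1C2(C)C | intermediate
9 | spirocyclohexanone Meldrum's ester (C=O at x, next to a) | CC1(C)OC(=O)C2(C(=O)O1)C(=O)CCC[C@@]21CC[C@@H]2C[C@H]1C2(C)C | intermediate
10 | trifluoroacetyl ketone (COCF3 on b of 9) | CC1(C)OC(=O)C2(C(=O)O1)C(=O)C(C(=O)C(F)(F)F)CC[C@@]21CC[C@@H]2C[C@H]1C2(C)C | intermediate
11 | α-diazo ketone (diazo group on b of 9) | CC1(C)OC(=O)C2(C(=O)O1)C(=O)C(=[N+]=[N-])CC[C@@]21CC[C@@H]2C[C@H]1C2(C)C | intermediate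
12 | ketene (cyclopentane ring B a–b–c–d–e; b=C=O) | CC1(C)OC(=O)C2(C(=O)O1)C(=C=O)CC[C@@]21CC[C@@H]2C[C@H]1C2(C)C | intermediate
13 | ring-contracted methyl ester (CO2Me on b; both epimers at b; Meldrum's ring on a) | CC1(C)OC(=O)C2(C(=O)O1)C(C(=O)OC)CC[C@@]21CC[C@@H]2C[C@H]1C2(C)C | intermediate
14 | malonic half ester (a carries CO2Me and CO2H, either way round; CO2Me on b on the face of pinane C3) | COC(=O)C2(C(O)=O)[C@@H](C(=O)OC)CC[C@@]21CC[C@@H]2C[C@H]1C2(C)C | intermediate
15 | triester (a carries two CO2Me; CO2Me on b on the ring B face of the pinane C3 methylene) | COC(=O)C2(C(=O)OC)[C@@H](C(=O)OC)CC[C@@]21CC[C@@H]2C[C@H]1C2(C)C | intermediate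
16 | hydroxy diester (C(OH)Me2 on b; two CO2Me on a) | COC(=O)C2(C(=O)OC)[C@@H](C(C)(C)O)CC[C@@]21CC[C@@H]2C[C@H]1C2(C)C | intermediate
17 | lactone ester (γ-lactone O–CMe2–b–a–C(=O) cis-fused on ring B; CO2Me on a trans to the carbinol carbon) | CC3(C)OC(=O)[C@@]2(C(=O)OC)[C@@H]3CC[C@@]21CC[C@@H]2C[C@H]1C2(C)C | intermediate
18 | lactone acid (17 with CO2H in place of CO2Me) | CC3(C)OC(=O)[C@@]2(C(O)=O)[C@@H]3CC[C@@]21CC[C@@H]2C[C@H]1C2(C)C | intermediate
19 | pentan-3-one | CCC(=O)CC | starting material
20 | acid chloride of 18 | CC3(C)OC(=O)[C@@]2(C(Cl)=O)[C@@H]3CC[C@@]21CC[C@@H]2C[C@H]1C2(C)C | intermediate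
21 | lactone β-diketone (a–C(=O)–CH(CH3)–C(=O)–CH2CH3 on a; methine epimers) | CC3(C)OC(=O)[C@@]2(C(=O)C(C)C(=O)CC)[C@@H]3CC[C@@]21CC[C@@H]2C[C@H]1C2(C)C | intermediate
22 | gem-dimethyl lactone β-diketone (a–C(=O)–C(CH3)2–C(=O)–CH2CH3) | CC3(C)OC(=O)[C@@]2(C(=O)C(C)(C)C(=O)CC)[C@@H]3CC[C@@]21CC[C@@H]2C[C@H]1C2(C)C | intermediate
23 | hydroxy trione, drawn as the enol at r (ring A a–p–q–r–s–t closed; C(OH)Me2 on b cis to t) | OC1=C(C)C(=O)[C@@]2(C(=O)C1(C)C)[C@@H](C(C)(C)O)CC[C@@]21CC[C@@H]2C[C@H]1C2(C)C | intermediate
24 | methyl enol ether carbinol (OMe on r; C(OH)Me2 on b) | COC1=C(C)C(=O)[C@@]2(C(=O)C1(C)C)[C@@H](C(C)(C)O)CC[C@@]21CC[C@@H]2C[C@H]1C2(C)C | intermediate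
25 | isopropenyl compound (prop-1-en-2-yl on b) | COC1=C(C)C(=O)[C@@]2(C(=O)C1(C)C)[C@@H](C(C)=C)CC[C@@]21CC[C@@H]2C[C@H]1C2(C)C | intermediate
26 | (1S,2R,2′R,3′R,5R)-4″-methoxy-3″,5″,5″,6,6-pentamethyl-3′-(propan-2-yl)dispiro[bicyclo[3.1.1]heptane-2,1′-cyclopentane-2′,1″-cyclohex[3]ene]-2″,6″-dione (R at e, a and b) | COC1=C(C)C(=O)[C@@]2(C(=O)C1(C)C)[C@@H](C(C)C)CC[C@@]21CC[C@@H]2C[C@H]1C2(C)C | target

## Step count and least certain steps

Total step count: 16. Longest linear sequence: 16 steps (1 to 26); 3, 5 and 19 are bought.

**Step 3 (key step).** The cycloaddition may be too slow at a tetrasubstituted, γ-enolisable alkene. The diene may also add only in a Mukaiyama–Michael sense (bond d–e without closure onto a), or polymerise before it reacts. Fallback, stepwise formation of the same two bonds, setting out from 4: copper-catalysed conjugate addition of the Grignard reagent from 2-(3-bromopropyl)-1,3-dioxolane (CuBr·SMe2, THF, −40 °C) should attack e from the same open face and give the acetal-bearing 5-monosubstituted Meldrum's acid F1. Aqueous acid frees the aldehyde F2. The acidic C–H of the Meldrum's unit then adds to the aldehyde in a 6-(enolexo)-exo-trig aldol closure (catalytic piperidinium acetate), and the route is rejoined at 8.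

**Step 7.** The carbene may undergo a 1,2-hydrogen shift from c to give a cyclohexenone, or migration of the electron-poor quaternary carbon a may be slow enough for insertion into methanol to compete. Fallback, setting out from 9 (step 6 is then omitted): oxidative ring contraction with the trivalent iodine reagent PhI(OAc)2 in MeOH with HC(OMe)3 and catalytic H2SO4. The ketone is converted in situ into its enol ether, iodinated at b, and the a–x bond shifts to b as PhI leaves, giving the methyl ester directly. The route is rejoined at 13, and no new isolated compound arises (entry F0).

**Step 8.** Equilibration may fail to enrich the wanted epimer if the energy difference between the two faces at b is small or opposite to the assumption. Fallback under kinetic control, setting out from 15 of any epimer ratio: LiN(i-Pr)2 then PhSeBr gives the α-phenylselanyl triester F3. Oxidation with H2O2 and syn elimination of the selenoxide gives the cyclopentene triester F4 (alkene b=c). Hydrogenation over Pt/C then delivers hydrogen to b from the less hindered face, which is the complementary sense to thermodynamic control, and returns to 15.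

**Step 11.** Acyl substitution at a carbonyl flanked by two quaternary centres may be outrun by O-acylation of the enolate or by attack on the lactone. Fallback through an aldehyde, which needs no tetrahedral intermediate at a crowded acyl carbon, setting out from 18: BH3·SMe2 reduces the acid selectively to the neopentyl alcohol F5; Dess–Martin oxidation gives the aldehyde F6; aldol addition of the lithium enolate of 19 gives the β-hydroxy ketone F7; a second Dess–Martin oxidation rejoins the route at 21.

**Step 13.** The simple ketone enolate may not add to the congested lactone carbonyl, or the non-enolisable 1,3-diketone of 22 may fragment by retro-Claisen cleavage instead. Fallback, setting out from 21 (step 12 is then omitted):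
- LiN(i-Pr)2 (2.2 equiv) forms the 1,3-diketone dianion, whose terminal carbanion is far more nucleophilic and closes onto the lactone to give the 2,4-dimethyl hydroxy trione F8.
- TsOH with removal of water condenses the tertiary alcohol with the only carbonyl it can reach (t) to the cyclic enol ether F9 (the structure of A6).
- MeI/K2CO3 methylates the one remaining doubly activated carbon, q, to the gem-dimethyl cyclic enol ether F10.
- Me3OBF4 with 2,6-di-tert-butylpyridine methylates the carbonyl oxygen at r, and the resulting oxocarbenium ion loses its tertiary alkyl group as the alkene. This rejoins the route at 25 with the methoxy position fixed by construction.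

**Step 14.** Alkylation may show poor site selectivity between the two enol oxygens. Fallback with thermodynamic in place of kinetic control, setting out from 23: the regioisomeric methyl ether F11 (methoxy on t) is not discarded but taken through the conditions of steps 15 and 16 to its isopropenyl analogue F12 and its isopropyl analogue F13. F13 is then equilibrated with MeOH, HC(OMe)3 and TsOH, under which the two vinylogous esters interconvert through a common dimethoxy cation, and the less congested isomer should prevail. The route is rejoined at 26.

Further compounds

F1 | step 3 | 5-monosubstituted Meldrum's acid carrying on C5 the pinane C2 carbon with a 3-(1,3-dioxolan-2-yl)propyl chain anti to the gem-dimethyl bridge | CC1(C)OC(=O)C(C(=O)O1)[C@@]1(CCCC2OCCO2)CC[C@@H]2C[C@H]1C2(C)C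
F2 | step 3 | aldehyde from F1 (4-oxobutyl chain on pinane C2) | CC1(C)OC(=O)C(C(=O)O1)[C@@]1(CCCC=O)CC[C@@H]2C[C@H]1C2(C)C
F0 | step 7 | none | none
F3 | step 8 | α-phenylselanyl triester (SePh and CO2Me on b) | COC(=O)C2(C(=O)OC)C([Se]c3ccccc3)(C(=O)OC)CC[C@@]21CC[C@@H]2C[C@H]1C2(C)C
F4 | step 8 | cyclopentene triester (alkene b=c) | COC(=O)C2(C(=O)OC)C(C(=O)OC)=CC[C@@]21CC[C@@H]2C[C@H]1C2(C)C
F5 | step 11 | lactone neopentyl alcohol (CH2OH on a in place of CO2H of 18) | CC3(C)OC(=O)[C@@]2(CO)[C@@H]3CC[C@@]21CC[C@@H]2C[C@H]1C2(C)C
F6 | step 11 | lactone aldehyde (CHO on a) | CC3(C)OC(=O)[C@@]2(C=O)[C@@H]3CC[C@@]21CC[C@@H]2C[C@H]1C2(C)C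
F7 | step 11 | lactone β-hydroxy ketone (aldol of F6 with pentan-3-one) | CC3(C)OC(=O)[C@@]2(C(O)C(C)C(=O)CC)[C@@H]3CC[C@@]21CC[C@@H]2C[C@H]1C2(C)C
F8 | step 13 | 2,4-dimethyl hydroxy trione (ring A with CH(CH3) at q and s; C(OH)Me2 on b) | CC1C(=O)C(C)C(=O)C2(C1=O)[C@@H](C(C)(C)O)CC[C@@]21CC[C@@H]2C[C@H]1C2(C)C
F9 | step 13 | cyclic enol ether (O on t linked to CMe2 on b; CH(CH3) at q) | CC1=C2OC(C)(C)[C@H]3CC[C@@]4(CC[C@@H]5C[C@H]4C5(C)C)[C@@]23C(=O)C(C)C1=O
F10 | step 13 | gem-dimethyl cyclic enol ether (F9 methylated at q) | CC1=C2OC(C)(C)[C@H]3CC[C@@]4(CC[C@@H]5C[C@H]4C5(C)C)[C@@]23C(=O)C(C)(C)C1=O
F11 | step 14 | regioisomeric methyl enol ether carbinol (OMe on t, C=O at r) | CC1=C(OC)[C@@]2(C(=O)C(C)(C)C1=O)[C@@H](C(C)(C)O)CC[C@@]21CC[C@@H]2C[C@H]1C2(C)C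
F12 | step 14 | regioisomeric isopropenyl compound (OMe on t) | CC1=C(OC)[C@@]2(C(=O)C(C)(C)C1=O)[C@@H](C(C)=C)CC[C@@]21CC[C@@H]2C[C@H]1C2(C)C
F13 | step 14 | regioisomer of the target (OMe on t, C=O at r) | CC1=C(OC)[C@@]2(C(=O)C(C)(C)C1=O)[C@@H](C(C)C)CC[C@@]21CC[C@@H]2C[C@H]1C2(C)C
A1 | alternative 1 | allylic methyl carbonate of the pin-3-en-2-yl phloroglucinol (free OH and OSi(i-Pr)3 ortho to the pinane carbon) | COC(=O)OC/C(C)=C/CC[C@]1(c2c(O)c(C)c(OC)c(C)c2O[Si](C(C)C)(C(C)C)C(C)C)C=C[C@@H]2C[C@H]1C2(C)C
A2 | alternative 1 | spiro cyclohexa-2,4-dienone with isopropenyl on b and a silyl enol ether | COC1=C(C)C(=O)[C@@]2(C(O[Si](C(C)C)(C(C)C)C(C)C)=C1C)[C@@H](C(C)=C)CC[C@@]21C=C[C@@H]2C[C@H]1C2(C)C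
A3 | alternative 2 | nopinylidene ring A dione (2-alkylidene-5-methoxy-4,6,6-trimethylcyclohex-4-ene-1,3-dione) | COC1=C(C)C(=O)C(=C2CC[C@@H]3C[C@H]2C3(C)C)C(=O)C1(C)C
A4 | alternative 2 | dispiro cyclopropane joining ring A and the pinane | COC1=C(C)C(=O)C2(C(=O)C1(C)C)C[C@@]23CC[C@@H]2C[C@H]3C2(C)C
A5 | alternative 3 | symmetric 2,4-dimethyl spiro trione with isopropenyl on b | CC1C(=O)C(C)C(=O)C2(C1=O)[C@@H](C(C)=C)CC[C@@]21CC[C@@H]2C[C@H]1C2(C)C
A6 | alternative 3 | tricyclic 2,2-dimethyl cyclic enol ether cis-fused to ring B | CC1=C2OC(C)(C)[C@H]3CC[C@@]4(CC[C@@H]5C[C@H]4C5(C)C)[C@@]23C(=O)C(C)C1=O
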